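**Assumption:** the target (C22H36O4, 4-hydroxy-2-methoxy-6-tridecylphenyl acetate) has no stereocentres, so "single enantiomer" does not apply. The only stereo-element in the route is the alkene geometry of 3, which is erased by hydrogenation.

## Retrosynthetic overview

1. The free 4-OH comes from C–B oxidation of an aryl boronate. This places the acetate on the hindered 1-OH before the 4-oxygen exists, so the two oxygens never need differentiating.
2. The aryl boronate comes from sterically controlled Ir-catalysed C–H borylation of 2-methoxy-6-tridecylphenyl acetate. C4 is the only ring C–H with no ortho substituent.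
3. The acetate comes from 2-methoxy-6-tridecylphenol by acetylation.
4. The C13 chain comes from Wittig olefination of o-vanillin with a C12 ylide (C1 + C12), then hydrogenation.
5. No ring is formed; the benzene ring is bought intact in o-vanillin.

## Route

**Step 1**
Reactants: 1, o-vanillin (2-hydroxy-3-methoxybenzaldehyde); 2, dodecyltriphenylphosphonium bromide
Product: 3, 2-methoxy-6-(tridec-1-en-1-yl)phenol (Z-major E/Z mixture, used as such)
Conditions: 2 (2.3 equiv), KOtBu (2.3 equiv), THF, 0 °C → rt, 12 h; aq. NH4Cl work-up
Reagents that add atoms: dodecyltriphenylphosphonium bromide, CCCCCCCCCCCC[P+](c1ccccc1)(c1ccccc1)c1ccccc1.[Br-] (delivers the C12 alkylidene)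
Why: Wittig olefination with an unstabilised ylide, where the first equivalent of ylide deprotonates the phenol and the excess olefinates the phenoxide-aldehyde; alkene geometry is irrelevant.

**Step 2**
Reactants: 3, 2-methoxy-6-(tridec-1-en-1-yl)phenol
Product: 4, 2-methoxy-6-tridecylphenol
Conditions: H2 (1 atm), 10% Pd/C, EtOAc, rt
Reagents that add atoms: none
Why: Catalytic hydrogenation of a styrenyl alkene converges both isomers to the saturated chain; the phenol and aryl methyl ether are inert.

**Step 3**
Reactants: 4, 2-methoxy-6-tridecylphenol
Product: 5, 2-methoxy-6-tridecylphenyl acetate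
Conditions: Ac2O (1.5 equiv), pyridine, DMAP (5 mol%), CH2Cl2, 0 °C → rt
Reagents that add atoms: acetic anhydride, CC(=O)OC(C)=O
Why: DMAP-catalysed O-acylation drives the 2,6-disubstituted phenol to full conversion, and it is the only nucleophile present.

**Step 4**
Reactants: 5, 2-methoxy-6-tridecylphenyl acetate
Product: 6, 2-methoxy-4-(4,4,5,5-tetramethyl-1,3,2-dioxaborolan-2-yl)-6-tridecylphenyl acetate
Conditions: [Ir(OMe)(cod)]2 (1.5 mol%), dtbpy (3 mol%), B2pin2 (1.0 equiv), THF, 80 °C, 16 h
Reagents that add atoms: bis(pinacolato)diboron, CC1(C)OB(OC1(C)C)B1OC(C)(C)C(C)(C)O1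
Why: Ir-catalysed (Hartwig–Miyaura) C–H borylation is sterically controlled, so this 1,2,3-trisubstituted arene reacts at C4 (para to OAc), the only C–H not ortho to a substituent; aryl esters are tolerated.

**Step 5** (can be telescoped with Step 4 after evaporating the THF)
Reactants: 6, the aryl pinacol boronate
Product: 7, Ardisiphenol D (4-hydroxy-2-methoxy-6-tridecylphenyl acetate)
Conditions: Oxone (1.0 equiv), acetone/H2O 1:1, rt, 10 min; aq. NaHSO3 quench, neutral work-up
Reagents that add atoms: Oxone (potassium peroxymonosulfate, active component KHSO5), [K+].[O-]S(=O)(=O)OO (delivers the phenolic O)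
Why: Ipso oxidation of the C–B bond (boronate 1,2-aryl migration to peroxide oxygen) gives the phenol under neutral to mildly acidic conditions that leave the hindered aryl acetate in place.

## Compound list

1 | o-vanillin (2-hydroxy-3-methoxybenzaldehyde) | COc1cccc(C=O)c1O | starting material
2 | dodecyltriphenylphosphonium bromide | CCCCCCCCCCCC[P+](c1ccccc1)(c1ccccc1)c1ccccc1.[Br-] | starting material
3 | 2-methoxy-6-[(Z)-tridec-1-en-1-yl]phenol (Z-major, E/Z mixture) | CCCCCCCCCCC/C=C\c1cccc(OC)c1O | intermediate
4 | 2-methoxy-6-tridecylphenol | CCCCCCCCCCCCCc1cccc(OC)c1O | intermediate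
5 | 2-methoxy-6-tridecylphenyl acetate | CCCCCCCCCCCCCc1cccc(OC)c1OC(C)=O | intermediate
6 | 2-methoxy-4-(4,4,5,5-tetramethyl-1,3,2-dioxaborolan-2-yl)-6-tridecylphenyl acetate | CCCCCCCCCCCCCc1cc(B2OC(C)(C)C(C)(C)O2)cc(OC)c1OC(C)=O | intermediate
7 | Ardisiphenol D (4-hydroxy-2-methoxy-6-tridecylphenyl acetate) | CCCCCCCCCCCCCc1cc(O)cc(OC)c1OC(C)=O | target

## Summary

**Total step count:** 5 (4 isolations if Steps 4 and 5 are run one-pot).
**Longest linear sequence:** 5 steps from o-vanillin.

**Steps most likely to fail, with fallbacks:**

1. **Step 4 (C–H borylation: incomplete conversion or minor regioisomers).** Fallback: brominate phenol 4 para to the OH (NBS, MeCN) to 4-bromo-2-methoxy-6-tridecylphenol, acetylate, then Pd-catalysed Miyaura borylation (Pd(dppf)Cl2, B2pin2, KOAc) to reach the same boronate 6 with regiochemistry fixed by the bromination.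

2. **Step 5 (boronate oxidation: acetate loss or over-oxidation to the quinone).** Fallback: abandon the boron route. Oxidise phenol 4 with Fremy's salt to 2-methoxy-6-tridecyl-1,4-benzoquinone and reduce with Na2S2O4 to the hydroquinone. Then silylate the unhindered 4-OH selectively (TBSCl, imidazole), acetylate the hindered 1-OH, and remove the TBS group with HF·pyridine.

3. **Step 1 (Wittig on the free phenolic aldehyde: the phenoxide deactivates the carbonyl, giving low conversion).** Fallback: add dodecylmagnesium bromide (2.2 equiv) to o-vanillin to give the benzylic alcohol, then ionic deoxygenation (Et3SiH, TFA) to reach 4 directly. A second alternative is a B-alkyl Suzuki coupling of 2-bromo-6-methoxyphenol with the 9-BBN adduct of 1-tridecene.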